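**Retrosynthetic overview**

1. The propenol side chain is cut at the aryl–vinyl bond (Suzuki), so the benzo ring comes from an aryl bromide: 5-bromo-o-vanillin (1) → catechol (2).
2. The C6–C3 half is (E)-sinapyl alcohol (3), used as its phenol TBS ether (4) with the allylic OH left free.
3. Key disconnection: both C–O bonds of the dioxane ring at once. Catechol 2 is oxidised to the non-aromatic o-quinone (5), which reacts as an O=C–C=O heterodiene with alkene 4 under a chiral phosphoric acid. This forms the only new ring, rearomatises the arene and sets C2/C3 (trans and absolute), giving bromide 6.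
4. Endgame: 6 + alkenyl boronate (7) → 8, then global desilylation → target (9).

Assumptions: the SMILES is read as the (2S,3S)-trans-benzodioxane with an (E)-propenol; 1, 3, 7 and both TRIP enantiomers are taken as catalogue items. The TRIP enantiomer that gives (2S,3S) cannot be predicted for this new reaction; (R)-TRIP is written and (S)-TRIP is substituted if the first analytical run (chiral HPLC/CD) shows the opposite sense.

**Route**

Step 1
Reactants: 1, 5-bromo-2-hydroxy-3-methoxybenzaldehyde (5-bromo-o-vanillin)
Product: 2, 5-bromo-3-methoxybenzene-1,2-diol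
Conditions: 30% H2O2 (1.2 equiv), 1 M NaOH (1.1 equiv), H2O–THF, 0 °C → rt, N2; then 1 M HCl
Reagents that add atoms: hydrogen peroxide, OO
Why: Dakin oxidation (hydroperoxide adds to the o-hydroxy aldehyde, the aryl group migrates, the formate hydrolyses), as for o-vanillin itself; the aryl bromide is inert.

Step 2
Reactants: 3, (E)-sinapyl alcohol [4-[(E)-3-hydroxyprop-1-enyl]-2,6-dimethoxyphenol]
Product: 4, (E)-3-[4-(tert-butyldimethylsilyloxy)-3,5-dimethoxyphenyl]prop-2-en-1-ol
Conditions: NaH (1.0 equiv), THF–DMF (9:1), 0 °C; then TBSCl (1.05 equiv), 0 °C → rt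
Reagents that add atoms: TBSCl, CC(C)(C)[Si](C)(C)Cl
Why: Chemoselective O-silylation through the phenoxide (phenol about 5 pKa units more acidic than the allylic alcohol, so one equivalent of base gives only ArO⁻); the alkene geometry is untouched.

Step 3
Reactants: 2, 5-bromo-3-methoxybenzene-1,2-diol
Product: 5, 5-bromo-3-methoxycyclohexa-3,5-diene-1,2-dione (5-bromo-3-methoxy-o-benzoquinone)
Conditions: Ag2O (2.5 equiv), Na2SO4, CH2Cl2, −10 °C, dark, 20 min; cold filtration through Celite under Ar; solution used at once in Step 4
Reagents that add atoms: none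
Why: Two-electron oxidative dearomatisation of a catechol to its o-quinone (classical Ag2O oxidation); the 3,5-disubstitution slows quinone dimerisation.

Step 4
Reactants: 5, 5-bromo-3-methoxy-o-benzoquinone (1.3 equiv); 4, phenol-TBS sinapyl alcohol (1.0 equiv)
Product: 6, (2S,3S)-7-bromo-2-[4-(tert-butyldimethylsilyloxy)-3,5-dimethoxyphenyl]-3-(hydroxymethyl)-5-methoxy-2,3-dihydro-1,4-benzodioxine (trans)
Conditions: (R)-TRIP (10 mol %), 4 Å MS, CH2Cl2–toluene (1:1), −40 → −20 °C; aq. Na2S2O4 quench (excess 5 returns to 2)
Reagents that add atoms: none (all atoms come from 4 and 5)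
Why: Proposed new method: an asynchronous inverse-electron-demand oxa-Diels–Alder reaction in which the acid P–OH hydrogen-bonds the more basic carbonyl oxygen of 5 (C1=O, the vinylogous-ester carbonyl conjugated to the 3-OMe) while P=O binds the allylic OH of 4. The CH2OH-bearing alkene carbon is thereby delivered on one enantioface to the other quinone oxygen (O-2, next to OMe; this leaves the developing phenol at O-1, meta to both Br and OMe, the better-stabilised site). The benzylic carbon then closes suprafacially onto O-1, restoring aromaticity. The trans C2/C3 relationship follows from the (E)-alkene and is also the thermodynamic isomer; the absolute configuration comes from the chiral acid. Closest known chemistry: the thermal hetero-Diels–Alder reaction of o-quinones with styrenes to give 1,4-benzodioxanes, and chiral-phosphoric-acid-catalysed formal cycloadditions of quinone derivatives and o-quinone methides with hydroxyl-bearing styrenes.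

Step 5
Reactants: 6, bromobenzodioxane; 7, (E)-tert-butyldimethyl{[3-(4,4,5,5-tetramethyl-1,3,2-dioxaborolan-2-yl)prop-2-en-1-yl]oxy}silane (1.5 equiv)
Product: 8, (2S,3S)-2-[4-(tert-butyldimethylsilyloxy)-3,5-dimethoxyphenyl]-3-(hydroxymethyl)-5-methoxy-7-[(E)-3-(tert-butyldimethylsilyloxy)prop-1-enyl]-2,3-dihydro-1,4-benzodioxine
Conditions: SPhos Pd G3 (3 mol %), K3PO4 (3 equiv), THF–H2O (10:1), 50 °C
Reagents that add atoms: none (the new C3 unit comes from 7)
Why: Suzuki–Miyaura coupling; the SPhos ligand allows oxidative addition into the electron-rich aryl bromide and the (E)-alkenyl boronate transfers with retention. The free primary OH is tolerated, the ring stereocentres are not involved, and any partial loss of the aryl TBS group is harmless because Step 6 removes it.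

Step 6
Reactants: 8, bis-silyl ether
Product: 9, 4-[(2S,3S)-3-(hydroxymethyl)-7-[(E)-3-hydroxyprop-1-enyl]-5-methoxy-2,3-dihydro-1,4-benzodioxin-2-yl]-2,6-dimethoxyphenol (target)
Conditions: TBAF (3 equiv), AcOH (3 equiv), THF, 0 °C → rt; aq. NH4Cl
Reagents that add atoms: none
Why: Fluoride-mediated cleavage of both the aryl and alkyl Si–O bonds; the acetic acid buffer keeps the liberated p-hydroxybenzyl aryl ether away from strong base (which could open the ring via a quinone methide), so C2, C3 and the (E)-alkene are unchanged.

**Compound list**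

1 | 5-bromo-2-hydroxy-3-methoxybenzaldehyde | COc1cc(Br)cc(C=O)c1O | starting material
2 | 5-bromo-3-methoxybenzene-1,2-diol | COc1cc(Br)cc(O)c1O | intermediate
3 | (E)-sinapyl alcohol | COc1cc(/C=C/CO)cc(OC)c1O | starting material
4 | (E)-3-[4-(tert-butyldimethylsilyloxy)-3,5-dimethoxyphenyl]prop-2-en-1-ol | COc1cc(/C=C/CO)cc(OC)c1O[Si](C)(C)C(C)(C)C | intermediate
5 | 5-bromo-3-methoxycyclohexa-3,5-diene-1,2-dione | COC1=CC(Br)=CC(=O)C1=O | intermediate (used in solution)
6 | (2S,3S)-7-bromo-2-[4-(TBSO)-3,5-dimethoxyphenyl]-3-(hydroxymethyl)-5-methoxy-2,3-dihydro-1,4-benzodioxine | COc1cc([C@@H]2Oc3cc(Br)cc(OC)c3O[C@H]2CO)cc(OC)c1O[Si](C)(C)C(C)(C)C | intermediate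
7 | (E)-tert-butyldimethyl{[3-(pinacolboryl)prop-2-en-1-yl]oxy}silane | CC(C)(C)[Si](C)(C)OC/C=C/B1OC(C)(C)C(C)(C)O1 | starting material
8 | (2S,3S)-2-[4-(TBSO)-3,5-dimethoxyphenyl]-3-(hydroxymethyl)-5-methoxy-7-[(E)-3-(TBSO)prop-1-enyl]-2,3-dihydro-1,4-benzodioxine | COc1cc([C@@H]2Oc3cc(/C=C/CO[Si](C)(C)C(C)(C)C)cc(OC)c3O[C@H]2CO)cc(OC)c1O[Si](C)(C)C(C)(C)C | intermediate
9 | 4-[(2S,3S)-3-(hydroxymethyl)-7-[(E)-3-hydroxyprop-1-enyl]-5-methoxy-2,3-dihydro-1,4-benzodioxin-2-yl]-2,6-dimethoxyphenol | COc1cc([C@@H]2Oc3cc(/C=C/CO)cc(OC)c3O[C@H]2CO)cc(OC)c1O | target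

**Totals**

Total step count: 6 (Steps 3 and 4 are run as one telescoped operation).
Longest linear sequence: 5 steps (1 → 2 → 5 → 6 → 8 → 9).

**Steps most likely to fail**

1. Step 4 (asymmetric quinone cycloaddition). It is unprecedented in enantioselective form. The risks are low or wrong-sense ee, C-attack on the quinone ring (Michael or [3+2] products), and the wrong O-regiochemistry.
 Fallback: set the CH2OH-bearing centre first by a cinchona-alkaloid-catalysed [4+2] of quinone 5 with the ketene enolate of 3-[4-(silyloxy)-3,5-dimethoxyphenyl]propanoyl chloride, giving a 1,4-benzodioxin-2-one. Open the lactone reductively (LiBH4) to the 2-aryloxy-3-arylpropan-1-ol carrying a free ortho-phenol. Then close the benzylic C–O bond by oxidising the desilylated syringyl unit to its p-quinone methide (Ag2O), which cyclises to the trans ring.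

2. Step 3 (o-quinone 5). It may dimerise or decompose before it is used.
 Fallback: stop preparing it as a discrete batch. Generate it continuously in line (packed bed of silica-supported NaIO4 or a flow electrolysis cell) and feed it straight into the cold solution of 4 and catalyst, so it is consumed as it forms.

3. Step 2 (phenol-selective silylation of the air-sensitive sinapyl alcohol). Silylation at the wrong oxygen, bis-silylation or oxidative loss of 3 are possible.
 Fallback: build 4 from syringaldehyde, where no competing OH exists: TBSCl/imidazole, Horner–Wadsworth–Emmons olefination with triethyl phosphonoacetate, then DIBAL-H reduction to the (E)-allylic alcohol.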